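**Retrosynthetic overview**
- The only ring, the ten-membered carbocycle, is closed last: C3–C4 by Ni/Cr (Nozaki–Hiyama–Kishi) coupling of a (Z)-iodoalkene with an aldehyde, which also creates the free C4 carbinol.
- The C1-acetate/C9-benzoate anti-1,3-diol comes from a beta-hydroxy ketone by Evans–Tishchenko reduction with benzaldehyde, then acetylation.
- That ketone is cut at C9–C10: syn boron aldol of a west (Z)-iodoenone (C1–C3, C10, isopropyl) with an east (Z)-beta,gamma-unsaturated aldehyde (C4–C9).
- West piece from but-2-yn-1-ol (Red-Al/I2 fixes the Z iodoalkene) and an isobutyl Grignard; east piece from m-cresol (Birch reduction/selective ozonolysis fixes the Z trisubstituted alkene).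
- Ring order: no ring is formed before the final step.

Assumption: the SMILES is read literally – ring numbered C1 (CHOAc), C2=C3(Me), C4 (CHOH), C5, C6=C7(Me), C8, C9 (CHOBz), C10 (CH-iPr); both alkenes Z (ring carbons cis); configuration 1S,4R,9S,10R.

**West fragment**

Step 1
Reactants: 1 but-2-yn-1-ol
Product: 3 (2Z)-3-iodobut-2-en-1-ol, via cyclic alkenylalanate 2 (not isolated)
Conditions: NaAlH2(OCH2CH2OMe)2 (Red-Al), THF, 0 °C to rt; then I2, THF, −78 to 0 °C
Reagents that add atoms: iodine, II
Why: Hydroxyl-directed trans-hydroalumination of the propargylic alcohol (Corey-type Red-Al reduction) puts aluminium on C3 cis to the CH2O group in the cyclic alanate 2, and iodinolysis of the C–Al bond with retention gives only the Z iodoalkene that later becomes the Z C2=C3 alkene of the ring.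

Step 2
Reactants: 3 (2Z)-3-iodobut-2-en-1-ol
Product: 4 (2Z)-3-iodobut-2-enal
Conditions: MnO2, CH2Cl2, rt, dark
Reagents that add atoms: none
Why: Chemoselective MnO2 oxidation of a primary allylic alcohol under neutral conditions that leave the Z iodoalkene geometry untouched.

Step 3
Reactants: 4 (2Z)-3-iodobut-2-enal; 5 isobutylmagnesium bromide
Product: 6 (2Z)-2-iodo-6-methylhept-2-en-4-ol (racemic at C4)
Conditions: Et2O, −78 °C; aq NH4Cl
Reagents that add atoms: none
Why: Grignard 1,2-addition to the unhindered enal at low temperature is faster than conjugate addition–elimination at the iodide-bearing carbon; the new carbinol centre is racemic and is erased in step 4.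

Step 4
Reactants: 6 (2Z)-2-iodo-6-methylhept-2-en-4-ol
Product: 7 (2Z)-2-iodo-6-methylhept-2-en-4-one
Conditions: Dess–Martin periodinane, CH2Cl2, 0 °C to rt
Reagents that add atoms: none
Why: Dess–Martin oxidation of the secondary allylic alcohol gives the beta-iodoenone under non-basic conditions that do not isomerise the Z alkene.

**East fragment**

Step 5
Reactants: 8 3-methylphenol (m-cresol)
Product: 9 1-methoxy-3-methylbenzene
Conditions: MeI, K2CO3, acetone, reflux
Reagents that add atoms: iodomethane, CI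
Why: Williamson O-methylation of the phenoxide.

Step 6
Reactants: 9 1-methoxy-3-methylbenzene
Product: 10 1-methoxy-5-methylcyclohexa-1,4-diene
Conditions: Li, NH3 (l), THF, t-BuOH, −78 to −33 °C
Reagents that add atoms: none
Why: Birch reduction leaves both donor substituents on the residual alkenes, giving the 1,4-diene in which the future C6=C7 alkene is locked cis inside the six-membered ring.

Step 7
Reactants: 10 1-methoxy-5-methylcyclohexa-1,4-diene
Product: 12 methyl (3Z)-6,6-dimethoxy-3-methylhex-3-enoate, via aldehyde ester 11 (not isolated)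
Conditions: O3 (1 equiv), CH2Cl2/MeOH, −78 °C; Me2S, −78 °C to rt; then HC(OMe)3, PPTS (cat.), MeOH, rt
Reagents that add atoms: ozone, [O-][O+]=O; trimethyl orthoformate, COC(OC)OC
Why: Ozone attacks the electron-rich enol ether far faster than the trialkyl alkene (Corey's Birch–selective ozonolysis tactic), so ring cleavage gives the methyl ester (future C9) and the aldehyde (future C4) with the Z alkene preserved, and the aldehyde is masked in the same flask as its dimethyl acetal.

Step 8
Reactants: 12 methyl (3Z)-6,6-dimethoxy-3-methylhex-3-enoate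
Product: 13 (3Z)-6,6-dimethoxy-3-methylhex-3-enal
Conditions: i-Bu2AlH (1.05 equiv), CH2Cl2, −78 °C; MeOH, aq potassium sodium tartrate
Reagents that add atoms: none
Why: Partial ester reduction with i-Bu2AlH stops at the tetrahedral aluminium hemiacetal at −78 °C and releases the beta,gamma-unsaturated aldehyde only on neutral work-up, so it is used at once before it can conjugate.

**Union and endgame**

Step 9
Reactants: 7 (2Z)-2-iodo-6-methylhept-2-en-4-one; 13 (3Z)-6,6-dimethoxy-3-methylhex-3-enal
Product: 15 (2Z,5R,6S,8Z)-6-hydroxy-2-iodo-11,11-dimethoxy-8-methyl-5-(propan-2-yl)undeca-2,8-dien-4-one, via (Z)-enol borinate 14 (not isolated)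
Conditions: (+)-Ipc2BOTf [from (−)-α-pinene], i-Pr2NEt, CH2Cl2, −78 °C; then 13, −78 to −20 °C; H2O2, MeOH, pH 7 buffer, 0 °C
Reagents that add atoms: none
Why: Paterson asymmetric boron aldol – the triflate/hindered amine pair gives the (Z)-enol borinate 14 on the only enolisable side of 7, which adds through a chair Zimmerman–Traxler transition state to give the 5,6-syn adduct, and the isopinocampheyl groups of the (−)-α-pinene-derived reagent direct attack to the re face of 13 (ethyl-ketone-type enolates of the (+)-α-pinene-derived reagent attack the si face), setting C9 (S) and C10 (R) of the target.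

Step 10
Reactants: 15 (2Z,5R,6S,8Z)-6-hydroxy-2-iodo-11,11-dimethoxy-8-methyl-5-(propan-2-yl)undeca-2,8-dien-4-one; 16 benzaldehyde
Product: 18 (2Z,4R,5R,6S,8Z)-4-(acetyloxy)-2-iodo-11,11-dimethoxy-8-methyl-5-(propan-2-yl)undeca-2,8-dien-6-yl benzoate, via hydroxy benzoate 17 (not isolated)
Conditions: SmI2 (0.3 equiv), THF, −10 °C; then Ac2O, pyridine, DMAP, 0 °C to rt
Reagents that add atoms: acetic anhydride, CC(=O)OC(C)=O
Why: Evans–Tishchenko reduction – the samarium-bound hemiacetal formed from the C6 hydroxyl and benzaldehyde delivers hydride intramolecularly to the ketone through a chair-like transition state, giving the 1,3-anti carbinol (C1 of the target, S there) with the benzoyl group left on the original hydroxyl, and the free allylic alcohol is acetylated in the same flask before acyl migration can occur.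

Step 11
Reactants: 18 (2Z,4R,5R,6S,8Z)-4-(acetyloxy)-2-iodo-11,11-dimethoxy-8-methyl-5-(propan-2-yl)undeca-2,8-dien-6-yl benzoate
Product: 19 (3Z,6S,7R,8R,9Z)-8-(acetyloxy)-10-iodo-4-methyl-1-oxo-7-(propan-2-yl)undeca-3,9-dien-6-yl benzoate
Conditions: LiBF4, MeCN/H2O (50:1), rt
Reagents that add atoms: water, O
Why: Mild Lewis-acid hydrolysis of the dimethyl acetal (Lipshutz LiBF4 conditions) frees the aldehyde without touching the esters, the allylic acetate or the iodoalkene and without moving the beta,gamma alkene into conjugation.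

Step 12
Reactants: 19 (3Z,6S,7R,8R,9Z)-8-(acetyloxy)-10-iodo-4-methyl-1-oxo-7-(propan-2-yl)undeca-3,9-dien-6-yl benzoate
Product: 20 (1S,2Z,4R,6Z,9S,10R)-9-(benzoyloxy)-4-hydroxy-3,7-dimethyl-10-(propan-2-yl)cyclodeca-2,6-dien-1-yl acetate
Conditions: CrCl2 (0.2 equiv), (S)-N-[2-(4-tert-butyl-4,5-dihydro-1,3-oxazol-2-yl)-6-methoxyphenyl]methanesulfonamide (0.22 equiv), 1,8-bis(dimethylamino)naphthalene (0.22 equiv), NiCl2·(2,9-dimethyl-1,10-phenanthroline) (0.05 equiv), Mn, Cp2ZrCl2, LiCl, MeCN, rt, slow addition of 19 (final 2 mM)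
Reagents that add atoms: none
Why: Proposed new method: a chromium-catalytic, ligand-controlled Nozaki–Hiyama–Kishi closure of a ten-membered carbocycle – zerovalent nickel (from the NiCl2 complex and Mn) inserts into the C–I bond of the (Z)-2-iodoalkene with retention, the alkenyl group passes to the trivalent chromium centre held by the chiral oxazoline sulfonamide, the tethered aldehyde binds the same chromium and is attacked on its si face (ligand antipode chosen for this by analogy with the intermolecular model) to give the 4R carbinol, Cp2ZrCl2 strips the product alkoxide so that Mn returns chromium to the divalent state, and slow addition lets ring closure outrun dimerisation; the closest known chemistry is Kishi's catalytic asymmetric Ni/Cr coupling of iodoalkenes with aldehydes, established between separate partners and for large rings but not for catalyst-controlled closure of a strained ten-membered carbocycle onto a beta,gamma-unsaturated aldehyde.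

**Compound list**
1 | but-2-yn-1-ol | CC#CCO | starting material
2 | sodium 2,2-bis(2-methoxyethoxy)-3-methyl-2,5-dihydro-1,2-oxaluminol-2-uide (cyclic (Z)-alkenylalanate) | CC1=CCO[Al-]1(OCCOC)OCCOC.[Na+] | intermediate
3 | (2Z)-3-iodobut-2-en-1-ol | OC/C=C(/C)I | intermediate
4 | (2Z)-3-iodobut-2-enal | O=C/C=C(/C)I | intermediate
5 | isobutylmagnesium bromide (2-methylpropylmagnesium bromide) | CC(C)C[Mg]Br | starting material
6 | (2Z)-2-iodo-6-methylhept-2-en-4-ol (racemic at C4) | CC(C)CC(O)/C=C(/C)I | intermediate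
7 | (2Z)-2-iodo-6-methylhept-2-en-4-one | CC(C)CC(=O)/C=C(/C)I | intermediate
8 | 3-methylphenol (m-cresol) | Cc1cccc(O)c1 | starting material
9 | 1-methoxy-3-methylbenzene | COc1cccc(C)c1 | intermediate
10 | 1-methoxy-5-methylcyclohexa-1,4-diene | COC1=CCC=C(C)C1 | intermediate
11 | methyl (3Z)-3-methyl-6-oxohex-3-enoate | O=CC/C=C(/C)CC(=O)OC | intermediate
12 | methyl (3Z)-6,6-dimethoxy-3-methylhex-3-enoate | COC(OC)C/C=C(/C)CC(=O)OC | intermediate
13 | (3Z)-6,6-dimethoxy-3-methylhex-3-enal | COC(OC)C/C=C(/C)CC=O | intermediate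
14 | (2Z,4Z)-2-iodo-6-methylhepta-2,4-dien-4-yl bis[(1S,2R,3S,5S)-2,6,6-trimethylbicyclo[3.1.1]heptan-3-yl]borinate | CC(C)/C=C(\OB([C@H]1C[C@H]2C[C@@H]([C@@H]1C)C2(C)C)[C@H]1C[C@H]2C[C@@H]([C@@H]1C)C2(C)C)/C=C(/C)I | intermediate
15 | (2Z,5R,6S,8Z)-6-hydroxy-2-iodo-11,11-dimethoxy-8-methyl-5-(propan-2-yl)undeca-2,8-dien-4-one | COC(OC)C/C=C(/C)C[C@H](O)[C@@H](C(C)C)C(=O)/C=C(/C)I | intermediate
16 | benzaldehyde | O=Cc1ccccc1 | starting material
17 | (2Z,4R,5S,6S,8Z)-4-hydroxy-2-iodo-11,11-dimethoxy-8-methyl-5-(propan-2-yl)undeca-2,8-dien-6-yl benzoate | COC(OC)C/C=C(/C)C[C@H](OC(=O)c1ccccc1)[C@@H](C(C)C)[C@@H](O)/C=C(/C)I | intermediate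
18 | (2Z,4R,5R,6S,8Z)-4-(acetyloxy)-2-iodo-11,11-dimethoxy-8-methyl-5-(propan-2-yl)undeca-2,8-dien-6-yl benzoate | COC(OC)C/C=C(/C)C[C@H](OC(=O)c1ccccc1)[C@@H](C(C)C)[C@@H](OC(C)=O)/C=C(/C)I | intermediate
19 | (3Z,6S,7R,8R,9Z)-8-(acetyloxy)-10-iodo-4-methyl-1-oxo-7-(propan-2-yl)undeca-3,9-dien-6-yl benzoate | O=CC/C=C(/C)C[C@H](OC(=O)c1ccccc1)[C@@H](C(C)C)[C@@H](OC(C)=O)/C=C(/C)I | intermediate
20 | (1S,2Z,4R,6Z,9S,10R)-9-(benzoyloxy)-4-hydroxy-3,7-dimethyl-10-(propan-2-yl)cyclodeca-2,6-dien-1-yl acetate | CC(=O)O[C@H]1/C=C(/C)[C@H](O)C/C=C(/C)C[C@H](OC(=O)c2ccccc2)[C@H]1C(C)C | target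

**Step count**
Total: 12 steps. Longest linear sequence: 8 steps (steps 1–4 or steps 5–8, then steps 9–12).

**Three steps most likely to fail**

Step 12 (the proposed new ring closure). The risks are dimerisation, weak catalyst control at C4 against the ring's own bias, and conjugation of the aldehyde. The fallback uses known chemistry, sets out from 19 and comes back at 20. Classical ring closure with excess CrCl2 and catalytic NiCl2 in DMSO/THF at high dilution gives 20 mixed with its C4 epimer, (1S,2Z,4S,6Z,9S,10R)-9-(benzoyloxy)-4-hydroxy-3,7-dimethyl-10-(propan-2-yl)cyclodeca-2,6-dien-1-yl acetate F1. The unseparated mixture is oxidised with Dess–Martin periodinane to (1S,2Z,6Z,9S,10R)-9-(benzoyloxy)-3,7-dimethyl-4-oxo-10-(propan-2-yl)cyclodeca-2,6-dien-1-yl acetate F2. The C4 carbinol is then set by reagent-controlled reduction with (S)-Me-CBS and catecholborane (alkenyl side as the large group), returning 20; C4 is thus fixed by ketone reduction, not in the C–C bond-forming event.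

Step 9 (the aldol union). The risks are conjugation of aldehyde 13, activation of its acetal by free boron triflate, and modest or wrong-sense reagent control on this isobutyl iodoenone. The fallback sets out from 13 and comes back at 15, with the configuration set by an auxiliary. Lithiated (R)-4-benzyl-1,3-oxazolidin-2-one is acylated with 3-methylbutanoyl chloride to (4R)-4-benzyl-3-(3-methylbutanoyl)-1,3-oxazolidin-2-one F3. Its Bu2BOTf/i-Pr2NEt enolate adds to 13 to give the Evans syn adduct (4R)-4-benzyl-3-[(2R,3S,5Z)-3-hydroxy-8,8-dimethoxy-5-methyl-2-(propan-2-yl)oct-5-enoyl]-1,3-oxazolidin-2-one F4. Me3Al and N,O-dimethylhydroxylamine hydrochloride convert it to (2R,3S,5Z)-3-hydroxy-N,8,8-trimethoxy-N,5-dimethyl-2-(propan-2-yl)oct-5-enamide F5. 1-Propynylmagnesium bromide gives (5R,6S,8Z)-6-hydroxy-11,11-dimethoxy-8-methyl-5-(propan-2-yl)undec-8-en-2-yn-4-one F6, and anti hydroiodination (LiI, AcOH, MeCN) delivers the (Z)-beta-iodoenone 15.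

Step 10 (Evans–Tishchenko on a beta-hydroxy beta'-iodoenone). The risks are retro-aldol cleavage, cyclisation of the hydroxyl onto the iodoenone to a dihydropyranone, and benzoate migration. The fallback sets out from 15 and comes back at 17. The C6 hydroxyl is benzoylated first (benzoyl chloride, pyridine, 0 °C) to (2Z,5R,6S,8Z)-2-iodo-11,11-dimethoxy-8-methyl-4-oxo-5-(propan-2-yl)undeca-2,8-dien-6-yl benzoate F7. The ketone is then reduced under reagent control with Me-CBS (the enantiomer that delivers 4R) and catecholborane at −78 °C (branched C5 side as the large group) to give 17, here isolated, which is acetylated to 18 as in the second half of step 10.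

**Further compounds**
F1 | step 12 | (1S,2Z,4S,6Z,9S,10R)-9-(benzoyloxy)-4-hydroxy-3,7-dimethyl-10-(propan-2-yl)cyclodeca-2,6-dien-1-yl acetate | CC(=O)O[C@H]1/C=C(/C)[C@@H](O)C/C=C(/C)C[C@H](OC(=O)c2ccccc2)[C@H]1C(C)C
F2 | step 12 | (1S,2Z,6Z,9S,10R)-9-(benzoyloxy)-3,7-dimethyl-4-oxo-10-(propan-2-yl)cyclodeca-2,6-dien-1-yl acetate | CC(=O)O[C@H]1/C=C(/C)C(=O)C/C=C(/C)C[C@H](OC(=O)c2ccccc2)[C@H]1C(C)C
F3 | step 9 | (4R)-4-benzyl-3-(3-methylbutanoyl)-1,3-oxazolidin-2-one | CC(C)CC(=O)N1[C@H](Cc2ccccc2)COC1=O
F4 | step 9 | (4R)-4-benzyl-3-[(2R,3S,5Z)-3-hydroxy-8,8-dimethoxy-5-methyl-2-(propan-2-yl)oct-5-enoyl]-1,3-oxazolidin-2-one | COC(OC)C/C=C(/C)C[C@H](O)[C@@H](C(C)C)C(=O)N1[C@H](Cc2ccccc2)COC1=O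
F5 | step 9 | (2R,3S,5Z)-3-hydroxy-N,8,8-trimethoxy-N,5-dimethyl-2-(propan-2-yl)oct-5-enamide | COC(OC)C/C=C(/C)C[C@H](O)[C@@H](C(C)C)C(=O)N(C)OC
F6 | step 9 | (5R,6S,8Z)-6-hydroxy-11,11-dimethoxy-8-methyl-5-(propan-2-yl)undec-8-en-2-yn-4-one | COC(OC)C/C=C(/C)C[C@H](O)[C@@H](C(C)C)C(=O)C#CC
F7 | step 10 | (2Z,5R,6S,8Z)-2-iodo-11,11-dimethoxy-8-methyl-4-oxo-5-(propan-2-yl)undeca-2,8-dien-6-yl benzoate | COC(OC)C/C=C(/C)C[C@H](OC(=O)c1ccccc1)[C@@H](C(C)C)C(=O)/C=C(/C)I
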